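## Analysis of the target

The target (41) is a sesquilignan assembled from three phenylpropanoid units. Its core is a γ-butyrolactone (O1, C2 carbonyl, C3, C4, C5 methylene) with an arylmethyl group on C3 and another on C4, trans to each other (3R,4R). The C4 benzyl ring (ring B, 3-methoxy-4-oxyphenyl) is etherified at its 4-oxygen by C8 of an arylglycerol chain C7–C8–C9; C7 carries a hydroxyl and ring A (4-hydroxy-3-methoxyphenyl), and C7/C8 are (1R,2S), the erythro (anti) arrangement. The C3 benzyl ring is ring C of a 2,3-dihydrobenzofuran (phenylcoumaran) joined through coumaran C5, with a 7-methoxy group, a hydroxymethyl on coumaran C3 (R) and ring D (4-hydroxy-3-methoxyphenyl) on coumaran C2 (S), trans. The six stereocentres therefore form three vicinal pairs separated by aromatic rings, so no pair can pass its configuration to another and each must be set absolutely. Sensitive points are the two free phenols, the p-hydroxybenzylic alcohol at C7 (ionises in acid, can be hydrogenolysed), the benzylic C2–O bond of the coumaran, and the lactone, which is base-labile and epimerisable at C3. The difficulty lies less in any one ring than in joining three large, oxygen-rich fragments while the lactone pair is controlled at the point of union. The plan rests on one feature: lactone C3 and C4 each bear a CH2Ar group, trans, while C5 is a bare CH2. That is the imprint of a butenolide that has accepted a benzoyl anion equivalent at C4 and a benzylic electrophile at C3, with C5 free to carry a removable chiral alkoxy group during the addition.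

## Retrosynthetic reasoning

41 ← 40 ← 39. The two phenols and three alcohols are unmasked last: the three aryl benzyl ethers of 40 are cut, and before that the three silyl ethers of 39. This keeps every acidic proton out of the coupling and holds the p-oxybenzylic C7 oxygen as a silyl ether through all basic and reductive steps. The forward steps must remove silicon under buffered conditions and benzyl by hydrogenolysis without breaking the benzylic C7–O and coumaran C2–O bonds.

39 ← 36 ← 35. Lactone C5 (CH2) is traced to an acetal carbon bearing the menthyloxy group (36), and the CH2 between ring B and C4 to a 1,3-dithiane carbon (35). No skeletal bond is cut here; the two changes restore the groups that make the lactone bonds polar, the acetal as stereocontrol element and the dithiane as masked acyl anion. Forward, the C–S bonds are hydrogenolysed, then the acyl acetal is opened, reduced at C5 and re-closed on the unchanged carbonyl carbon C2, so the α/β placement of the two benzyl groups is kept.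

35 ⇒ 16 + 5 + 32. Two bonds on the lactone are cut: dithiane carbon–C4 and C3–CH2 (ring C side). The molecule divides most evenly here, into the ring A–B dithiane 16, the ring C–D bromide 32 and the four-carbon butenolide 5. The cut falls between the three stereo-pairs, so each aryl fragment arrives with one complete pair and the third pair is made in the union. Cutting at the C8–O aryl ether or inside the coumaran would leave the lactone centres to be built on an elaborated fragment with no controlling element nearby. Forward, lithiated 16 must add 1,4 to 5 anti to the menthyloxy group, and the enolate must be alkylated by 32 trans to the new C4 substituent.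

5 ← 3 + 4, 3 ← 1. The acetal C5–O bond of 5 is cut to hemiacetal 3 and (−)-menthol 4; 3 goes back to furfural 1 by oxidative excision of the formyl carbon. The forward acetalisation must deliver one C5 epimer, which crystallisation under equilibrating conditions provides.

16 ← 15 ← 14. After removal of the C7 silyl group, the C7–H bond is cut (alcohol 15 ← ketone 14). C7 is the one centre of this fragment not available from the chiral pool. Next to the aryloxy-bearing C8 it can be set by chelation-controlled hydride delivery, which gives the anti (erythro) pattern; an auxiliary-based syn-aldol between an aryloxyacetyl unit and aldehyde 24 would give the threo series instead.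

14 ← 11 + 13 (from 12), 11 ← 10 ← 7 + 9, 9 ← 8, 7 ← 6. Ketone 14 is cut at the C7–ring A bond to Weinreb amide 11 and Grignard reagent 13. Ester 10 is cut at the C8–O aryl ether bond to phenol 7 and hydroxy ester 9. This ether is the natural seam between rings A and B, and forming it with inversion brings C8 in from (R)-glycerate 8. The dithiane is installed on vanillin 6 at the outset. Thioacetalising a ring B aldehyde late would need a Lewis acid next to the ionisable benzylic C7–O bond and would also strip any ketal protection. For the same reason of economy C7–O and C9–O carry silyl ethers rather than a cyclic ketal: they arise directly from the reduction sequence and leave together with the coumaran silyl ether.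

32 ← 31 ← 30 ← 29. The bromide is traced through the benzylic alcohol 31 to methyl ester 30 and its free alcohol 29. Coumaran C5 is carried as an ester because it survives the boron enolate, hydride and acid steps without protection and is one reduction from the alcohol.

29 ← 28 ← 27. The coumaran is cut at O1–C2: the ring C phenol oxygen of 28 (unmasked from 27) captures a benzylic cation at C2. This closure is stereoconvergent, so only C3 has to be set beforehand.

27 ← 26 ← 23 + 24, 23 ← 20 + 21. The bond between the future coumaran C3 and C2 is cut by a syn-aldol between imide 23 and aldehyde 24; the auxiliary 21 fixes C3 and is then removed reductively, which also creates the CH2OH group.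

20 ← 19 ← 18 ← 17. The arylacetic acid is cut at the aryl–CH2 bond (the future C3a–C3 bond) to aryl bromide 18, the protected form of commercial bromophenol ester 17; the forward reaction is a palladium-catalysed coupling with a zinc ester enolate under neutral conditions.

## Alternatives that were turned down

Alternative 1: Ring contraction of a flavanone. The coumaran C3–C3a bond and the carbon on C3 are traced to C4 and the C4–C4a bond of the chroman-4-one A1. In the forward key step A1 is converted with an orthoformate and acid into its enol ether, a trivalent iodine diacetate oxidant adds at C3, and aryl carbon C4a shifts from C4 to C3 as the iodine leaves in its monovalent state. The six-membered ring contracts and C4 becomes the ester carbon of trans ester A2.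
- For: the heterocycle comes from simple aromatic ketone chemistry, the trans relationship is produced directly, and the C3 carbon appears at the ester oxidation level. On step count to the bare coumaran core it is probably shorter than steps 10–16 here.
- Against: A1 must be enantioenriched at C2, and flavanones open reversibly to the achiral hydroxychalcone under the acidic enol-ether conditions, so C2 can erode.
- Against: ring D is electron-rich and its migration from C2 to C3 (the isoflavone pathway) competes with the wanted shift; hence the tosylate in A2, which must later be exchanged.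
- Against: A2 carries bromine at C5, so the benzylic carbon that links to the lactone still has to be introduced by an aryl–carbon bond formation next to an ester.
- Comparison: the alternative solves only the coumaran and leaves the lactone pair and the fragment union undefined. The chosen strategy spends more steps on the coumaran but sets its C3 with a stoichiometric auxiliary of predictable sense and carries the C5 carbon from the start (17).

Alternative 2: Carbene C–H insertion. The coumaran C2–C3 bond is cut. Forward, diazo ester A3 is decomposed by a chiral dirhodium tetracarboxylate with N-phthaloyl-tert-leucinate ligands, and the carbene inserts into a benzylic C–H bond of the neighbouring 4-benzyloxy-3-methoxybenzyl ether to give cis ester A4.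
- For: one catalytic asymmetric step forms the C–C bond and both coumaran centres, and A4 already has the C5 carbon as a protected CH2OH. On atom economy and elegance it is stronger than the auxiliary aldol used here.
- Against: the insertion gives the cis isomer, so C3 must be epimerised under base. The ester enolate has the C2–O bond in the β position and can open by E1cB to an achiral cinnamate phenoxide, which puts C2 at risk.
- Against: the benzylic C–H bond is flanked by two very electron-rich rings, so oxonium ylide formation and hydride-transfer (zwitterionic) pathways compete with concerted insertion and can lower selectivity.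
- Against: A3 needs the same arylacetate as 20, so nothing is saved upstream.
- Comparison: the main risk would sit inside one fragment, and the lactone would still have to be built. The chosen strategy places the single high-risk step at the convergent union and uses only substrate- or auxiliary-controlled steps of known sense before it.

Alternative 3: Benzylic cation cyclisation as the organising step. The O1–C2 bond is cut. Forward, a boron Lewis acid ionises the benzylic alcohol of phenol diol A5 and the phenol oxygen captures the cation trans to the CH2OH group, giving bromo alcohol A6.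
- For: the closure is stereoconvergent and robust. On this point it is as strong as the chosen route, which uses the same type of closure as a supporting step (step 16, 28 → 29).
- Against, as a plan built around A6: the C5 bromine has to be turned into the benzylic CH2Br by metalation, formylation, reduction and bromination in the presence of the C3 hydroxymethyl group, where the chosen route needs one ester reduction (30 → 31).
- Against: the strategy defines neither how the lactone centres are set nor how the three fragments meet.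
- Comparison: the aryl bromide A6 offers more freedom for cross-coupling; the chosen strategy gives instead a defined, convergent construction of the lactone.

Key step: step 20

Remarks on the chemistry: methyl (R)-glycerate 8 and methyl 5-bromovanillate 17 are taken as purchasable, and Zn(BH4)2 is used as a stock solution in Et2O.

Abbreviations used in names:
- Men = (1R,2S,5R)-5-methyl-2-(propan-2-yl)cyclohexyl
- TBS = tert-butyldimethylsilyl; TBDPS = tert-butyldiphenylsilyl; MOM = methoxymethyl
- ArAB = 4-{[(1R,2S)-1-[4-(benzyloxy)-3-methoxyphenyl]-1-(TBS-oxy)-3-(TBDPS-oxy)propan-2-yl]oxy}-3-methoxyphenyl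
- ArCD = (2S,3R)-2-[4-(benzyloxy)-3-methoxyphenyl]-3-[(TBS-oxy)methyl]-7-methoxy-2,3-dihydro-1-benzofuran-5-yl

## Route

Step 1
Reactants: 1 furfural
Product: 3 5-hydroxyfuran-2(5H)-one, via furfural endoperoxide 2 (not isolated)
Conditions: O2, hν (visible), rose bengal (cat.), MeOH, 20 °C
Reagents that add atoms: oxygen, O=O
Why: Dye-sensitised singlet oxygen adds [4+2] across the furan; methanol attacks the formyl group of endoperoxide 2, which fragments with loss of the formyl carbon to the γ-hydroxybutenolide (furan photo-oxygenation).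

Step 2
Reactants: 3 5-hydroxyfuran-2(5H)-one; 4 (−)-menthol
Product: 5 (5R)-5-(Men-oxy)furan-2(5H)-one
Conditions: camphorsulfonic acid (cat.), toluene, reflux, Dean–Stark; crystallisation from petroleum ether, −20 °C; mother liquor re-equilibrated with acid
Reagents that add atoms: none
Why: Acid-catalysed acetal exchange of the pseudo-acid gives both C5 epimers, which interconvert under acid; the (5R) epimer should crystallise, so the mixture is funnelled to it (crystallisation-induced diastereomer transformation). This fixes the centre that later controls the lactone.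

Step 3
Reactants: 6 vanillin
Product: 7 4-(1,3-dithian-2-yl)-2-methoxyphenol
Conditions: HS(CH2)3SH, BF3·OEt2 (cat.), CH2Cl2, 0 °C → rt
Reagents that add atoms: propane-1,3-dithiol, SCCCS
Why: Lewis-acid thioacetalisation of an aromatic aldehyde; it is done here, on the simplest substrate, because no acid-labile group is yet present.

Step 4
Reactants: 8 methyl (2R)-2,3-dihydroxypropanoate
Product: 9 methyl (2R)-3-(TBDPS-oxy)-2-hydroxypropanoate
Conditions: TBDPSCl, imidazole, CH2Cl2, 0 °C
Reagents that add atoms: tert-butyl(chloro)diphenylsilane, CC(C)(C)[Si](Cl)(c1ccccc1)c1ccccc1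
Why: The bulky silyl chloride reacts selectively at the primary hydroxyl; the secondary hydroxyl next to the ester stays free for the ether formation.

Step 5
Reactants: 7 4-(1,3-dithian-2-yl)-2-methoxyphenol; 9 methyl (2R)-3-(TBDPS-oxy)-2-hydroxypropanoate
Product: 10 methyl (2S)-3-(TBDPS-oxy)-2-[4-(1,3-dithian-2-yl)-2-methoxyphenoxy]propanoate
Conditions: PPh3, iPrO2C–N=N–CO2iPr, THF, 0 °C → rt
Reagents that add atoms: none
Why: Mitsunobu etherification of an α-hydroxy ester with a phenol proceeds by SN2 with inversion, so the (2R) alcohol gives the (2S) aryl ether, which is the C8 configuration of the target.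

Step 6
Reactants: 10 methyl (2S)-3-(TBDPS-oxy)-2-[4-(1,3-dithian-2-yl)-2-methoxyphenoxy]propanoate
Product: 11 (2S)-3-(TBDPS-oxy)-2-[4-(1,3-dithian-2-yl)-2-methoxyphenoxy]-N-methoxy-N-methylpropanamide
Conditions: MeNH(OMe)·HCl, iPrMgCl, THF, −20 → 0 °C
Reagents that add atoms: N,O-dimethylhydroxylamine hydrochloride, CNOC.Cl
Why: The magnesium amide formed in the flask aminolyses the ester at low temperature (Weinreb amide formation); the fast acyl transfer should outrun α-deprotonation, so C8 is expected to keep its configuration.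

Step 7
Reactants: 11 (2S)-3-(TBDPS-oxy)-2-[4-(1,3-dithian-2-yl)-2-methoxyphenoxy]-N-methoxy-N-methylpropanamide; 12 1-(benzyloxy)-4-bromo-2-methoxybenzene
Product: 14 (2S)-1-[4-(benzyloxy)-3-methoxyphenyl]-3-(TBDPS-oxy)-2-[4-(1,3-dithian-2-yl)-2-methoxyphenoxy]propan-1-one, via arylmagnesium bromide 13 (not isolated)
Conditions: 12, Mg, THF, rt; then 11, THF, 0 °C; aq. NH4Cl
Reagents that add atoms: none
Why: Weinreb ketone synthesis: the chelated tetrahedral adduct prevents a second addition and keeps C8 from enolising until work-up; the dithiane C–H is not acidic enough to be attacked by the Grignard reagent.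

Step 8
Reactants: 14 (2S)-1-[4-(benzyloxy)-3-methoxyphenyl]-3-(TBDPS-oxy)-2-[4-(1,3-dithian-2-yl)-2-methoxyphenoxy]propan-1-one
Product: 15 (1R,2S)-1-[4-(benzyloxy)-3-methoxyphenyl]-3-(TBDPS-oxy)-2-[4-(1,3-dithian-2-yl)-2-methoxyphenoxy]propan-1-ol
Conditions: Zn(BH4)2, Et2O/CH2Cl2, −78 → −20 °C
Reagents that add atoms: none
Why: Cram-chelate reduction: zinc bridges the ketone oxygen and the α-aryloxy oxygen (helped by the ortho methoxy group), and hydride enters from the side of the C8 hydrogen, which sets C7 as (1R), anti to the aryloxy group (erythro). The bulky silyl ether should not form the competing six-membered chelate.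

Step 9
Reactants: 15 (1R,2S)-1-[4-(benzyloxy)-3-methoxyphenyl]-3-(TBDPS-oxy)-2-[4-(1,3-dithian-2-yl)-2-methoxyphenoxy]propan-1-ol
Product: 16 2-ArAB-1,3-dithiane
Conditions: TBSOTf, 2,6-lutidine, CH2Cl2, −78 → 0 °C
Reagents that add atoms: tert-butyldimethylsilyl trifluoromethanesulfonate, CC(C)(C)[Si](C)(C)OS(=O)(=O)C(F)(F)F
Why: Silylation of a hindered secondary alcohol with the silyl triflate; it removes the only acidic proton of the fragment before the organolithium step.

Step 10
Reactants: 17 methyl 3-bromo-4-hydroxy-5-methoxybenzoate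
Product: 18 methyl 3-bromo-5-methoxy-4-(methoxymethoxy)benzoate
Conditions: MOMCl, iPr2NEt, CH2Cl2, 0 °C → rt
Reagents that add atoms: chloromethyl methyl ether, COCCl
Why: O-alkylation of the phenol; the MOM ether is stable to the zinc, boron and hydride reagents that follow and is removed by the acid that later closes the coumaran.

Step 11
Reactants: 18 methyl 3-bromo-5-methoxy-4-(methoxymethoxy)benzoate
Product: 19 methyl 3-[2-(benzyloxy)-2-oxoethyl]-5-methoxy-4-(methoxymethoxy)benzoate
Conditions: BrZnCH2CO2Bn (from BrCH2CO2Bn, Zn, THF), tris(dibenzylideneacetone)dipalladium Pd2(dba)3 (cat.), XPhos (cat.), THF, 60 °C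
Reagents that add atoms: benzyl bromoacetate (used as its zinc reagent), BrCC(=O)OCc1ccccc1
Why: Negishi-type coupling of an aryl bromide with a Reformatsky reagent (α-arylation of a zinc ester enolate); the neutral zinc enolate tolerates the methyl ester and the MOM ether.

Step 12
Reactants: 19 methyl 3-[2-(benzyloxy)-2-oxoethyl]-5-methoxy-4-(methoxymethoxy)benzoate
Product: 20 [3-methoxy-5-(methoxycarbonyl)-2-(methoxymethoxy)phenyl]acetic acid
Conditions: H2 (1 atm), Pd/C, EtOAc, rt
Reagents that add atoms: none
Why: Hydrogenolysis cleaves only the benzyl ester; the methyl ester and the MOM ether are inert, and no aryl halide or other benzyl group is present at this stage.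

Step 13
Reactants: 20 [3-methoxy-5-(methoxycarbonyl)-2-(methoxymethoxy)phenyl]acetic acid; 21 (4S)-4-benzyl-1,3-oxazolidin-2-one
Product: 23 methyl 3-{2-[(4S)-4-benzyl-2-oxo-1,3-oxazolidin-3-yl]-2-oxoethyl}-5-methoxy-4-(methoxymethoxy)benzoate, via mixed pivalic anhydride 22 (not isolated)
Conditions: tBuCOCl, Et3N, THF, −20 °C; then 21, LiCl, −20 °C → rt
Reagents that add atoms: none
Why: The acid is activated as the mixed pivalic anhydride and acylates the oxazolidinone at the less hindered carbonyl under LiCl/amine conditions (standard N-acylation for Evans auxiliaries).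

Step 14
Reactants: 23 methyl 3-{2-[(4S)-4-benzyl-2-oxo-1,3-oxazolidin-3-yl]-2-oxoethyl}-5-methoxy-4-(methoxymethoxy)benzoate; 24 4-(benzyloxy)-3-methoxybenzaldehyde
Product: 26 (4S)-4-benzyl-3-[(2S,3S)-3-[4-(benzyloxy)-3-methoxyphenyl]-3-hydroxy-2-[3-methoxy-5-(methoxycarbonyl)-2-(methoxymethoxy)phenyl]propanoyl]-1,3-oxazolidin-2-one, via dibutylboron Z-enolate 25 (not isolated)
Conditions: Bu2BOTf, iPr2NEt, CH2Cl2, −78 → 0 °C; 24, −78 → 0 °C; pH 7 buffer, MeOH, H2O2, 0 °C
Reagents that add atoms: none
Why: Evans syn-aldol: the Z-boron enolate reacts through a closed Zimmerman–Traxler chair on the enolate face away from the auxiliary benzyl group. This sets the α-carbon (2S), the future coumaran C3, and gives the syn carbinol (3S), whose configuration is later erased.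

Step 15
Reactants: 26 (4S)-4-benzyl-3-[(2S,3S)-3-[4-(benzyloxy)-3-methoxyphenyl]-3-hydroxy-2-[3-methoxy-5-(methoxycarbonyl)-2-(methoxymethoxy)phenyl]propanoyl]-1,3-oxazolidin-2-one
Product: 27 methyl 3-[(1S,2R)-1-[4-(benzyloxy)-3-methoxyphenyl]-1,3-dihydroxypropan-2-yl]-5-methoxy-4-(methoxymethoxy)benzoate
Conditions: LiBH4, MeOH (1 equiv), THF, 0 °C
Reagents that add atoms: none
Why: Reductive removal of the auxiliary: the exocyclic imide carbonyl is far more electrophilic than the donor-substituted methyl benzoate, so the primary alcohol should form with the ester intact. The descriptor at the former α-carbon changes to R only through priority rules.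

Step 16
Reactants: 27 methyl 3-[(1S,2R)-1-[4-(benzyloxy)-3-methoxyphenyl]-1,3-dihydroxypropan-2-yl]-5-methoxy-4-(methoxymethoxy)benzoate
Product: 29 methyl (2S,3R)-2-[4-(benzyloxy)-3-methoxyphenyl]-3-(hydroxymethyl)-7-methoxy-2,3-dihydro-1-benzofuran-5-carboxylate, via free phenol 28 (not isolated)
Conditions: HCl (MeOH), 0 °C → rt
Reagents that add atoms: none
Why: Acid removes the MOM group and ionises the p-alkoxybenzylic alcohol; the phenol oxygen captures the cation in a 5-exo closure. The aryl group settles trans to the C3 hydroxymethyl group, so C2 (S) is set under control of C3 whatever the carbinol configuration (stereoconvergent SN1 closure); methanol as solvent leaves the methyl ester unchanged.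

Step 17
Reactants: 29 methyl (2S,3R)-2-[4-(benzyloxy)-3-methoxyphenyl]-3-(hydroxymethyl)-7-methoxy-2,3-dihydro-1-benzofuran-5-carboxylate
Product: 30 methyl (2S,3R)-2-[4-(benzyloxy)-3-methoxyphenyl]-3-[(TBS-oxy)methyl]-7-methoxy-2,3-dihydro-1-benzofuran-5-carboxylate
Conditions: TBSCl, imidazole, DMF, rt
Reagents that add atoms: tert-butyl(chloro)dimethylsilane, CC(C)(C)[Si](C)(C)Cl
Why: Standard silylation of the only free (primary) alcohol, needed before the ester is reduced to a second primary alcohol.

Step 18
Reactants: 30 methyl (2S,3R)-2-[4-(benzyloxy)-3-methoxyphenyl]-3-[(TBS-oxy)methyl]-7-methoxy-2,3-dihydro-1-benzofuran-5-carboxylate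
Product: 31 [(2S,3R)-2-[4-(benzyloxy)-3-methoxyphenyl]-3-[(TBS-oxy)methyl]-7-methoxy-2,3-dihydro-1-benzofuran-5-yl]methanol
Conditions: iBu2AlH (DIBAL-H), CH2Cl2, −78 → 0 °C; Rochelle salt
Reagents that add atoms: none
Why: Hydride reduction of the aryl ester to the benzylic alcohol; silyl and benzyl ethers and the coumaran are inert to the aluminium hydride.

Step 19
Reactants: 31 [(2S,3R)-2-[4-(benzyloxy)-3-methoxyphenyl]-3-[(TBS-oxy)methyl]-7-methoxy-2,3-dihydro-1-benzofuran-5-yl]methanol
Product: 32 (2S,3R)-2-[4-(benzyloxy)-3-methoxyphenyl]-5-(bromomethyl)-3-[(TBS-oxy)methyl]-7-methoxy-2,3-dihydro-1-benzofuran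
Conditions: CBr4, PPh3, CH2Cl2, 0 °C; used at once
Reagents that add atoms: carbon tetrabromide, BrC(Br)(Br)Br
Why: Appel bromination under neutral conditions; the p-alkoxybenzylic bromide is a very reactive alkylating agent and is therefore made immediately before use.

Step 20
Reactants: 16 2-ArAB-1,3-dithiane; 5 (5R)-5-(Men-oxy)furan-2(5H)-one; 32 (2S,3R)-2-[4-(benzyloxy)-3-methoxyphenyl]-5-(bromomethyl)-3-[(TBS-oxy)methyl]-7-methoxy-2,3-dihydro-1-benzofuran
Product: 35 (3R,4R,5R)-3-(ArCD-methyl)-4-(2-ArAB-1,3-dithian-2-yl)-5-(Men-oxy)oxolan-2-one, via 2-lithio-1,3-dithiane 33 (not isolated), via lithium enolate 34 (not isolated)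
Conditions: 16, n-BuLi (1.0 equiv), THF, −78 → −20 °C; 5, −78 °C; 32, DMPU, −78 → −40 °C; aq. NH4Cl
Reagents that add atoms: none
Why: Deprotonation of 16 at the dithiane carbon gives the soft, sulfur-stabilised carbanion 33, which adds 1,4 to butenolide 5; the resulting lithium enolate 34 is then C-alkylated by the benzylic bromide 32 in an SN2 reaction. The closest known reaction type is the tandem conjugate addition–enolate alkylation of 2-aryl-2-lithio-1,3-dithianes on 5-alkoxyfuran-2(5H)-ones with benzylic bromides, the established route to trans-dibenzylbutyrolactone lignans. No ring is closed; two C–C bonds are formed, dithiane carbon to C4 and C3 to the benzylic CH2. C4 (R) is controlled by the (5R) acetal carbon: the menthyloxy group shields its face of the flat butenolide, so the nucleophile enters anti to it. C3 (R) is controlled by the new C4 substituent: the quaternary dithianyl group blocks its own face of enolate 34, so the bromide approaches trans to it. The step needs 1,4- over 1,2-addition, which the delocalised dithiane anion and the acyl-acetal carbonyl favour, and C- over O-alkylation, which a lithium ester enolate with a soft benzylic bromide in THF/DMPU favours. The stereocentres already present in 16 and 32 are remote and are not deprotonated under these conditions, so control by the acetal should not depend on them.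

Step 21
Reactants: 35 (3R,4R,5R)-3-(ArCD-methyl)-4-(2-ArAB-1,3-dithian-2-yl)-5-(Men-oxy)oxolan-2-one
Product: 36 (3R,4R,5R)-3-(ArCD-methyl)-4-(ArAB-methyl)-5-(Men-oxy)oxolan-2-one
Conditions: NiCl2·6H2O, NaBH4, MeOH/THF, 0 °C
Reagents that add atoms: none
Why: Nickel boride formed in the flask hydrogenolyses the benzylic C–S bonds of the dithiane to CH2 (desulfurisation); this reagent is milder than Raney nickel and should leave aryl benzyl ethers, silyl ethers and the acyl acetal untouched.

Step 22
Reactants: 36 (3R,4R,5R)-3-(ArCD-methyl)-4-(ArAB-methyl)-5-(Men-oxy)oxolan-2-one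
Product: 39 (3R,4R)-3-(ArCD-methyl)-4-(ArAB-methyl)oxolan-2-one, via potassium formyl carboxylate 37 (not isolated), via potassium hydroxy carboxylate 38 (not isolated)
Conditions: KOH, NaBH4, EtOH/H2O, 0 °C → rt; then 1 M HCl to pH 3, rt
Reagents that add atoms: potassium hydroxide, [K+].[OH-] (its oxygen enters the carboxylate of 37 and may end as the lactone carbonyl oxygen)
Why: Hydroxide opens the pseudo-ester at C2, and the hemiacetal at C5 collapses to the aldehyde with release of menthol. Borohydride, present from the start, should reduce the aldehyde faster than it enolises, and mild acid closes the γ-lactone on the original carbonyl carbon; C3 and C4 are therefore retained and C5 becomes CH2.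

Step 23
Reactants: 39 (3R,4R)-3-(ArCD-methyl)-4-(ArAB-methyl)oxolan-2-one
Product: 40 (3R,4R)-3-{[(2S,3R)-2-[4-(benzyloxy)-3-methoxyphenyl]-3-(hydroxymethyl)-7-methoxy-2,3-dihydro-1-benzofuran-5-yl]methyl}-4-[(4-{[(1R,2S)-1-[4-(benzyloxy)-3-methoxyphenyl]-1,3-dihydroxypropan-2-yl]oxy}-3-methoxyphenyl)methyl]oxolan-2-one
Conditions: Bu4NF, AcOH, THF, 0 °C → rt
Reagents that add atoms: none
Why: Fluoride cleaves the three silyl ethers; acetic acid buffers the alkoxides so that the lactone is neither opened nor epimerised at C3, and with the phenols still benzylated no quinone methide can form at C7.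

Step 24
Reactants: 40 (3R,4R)-3-{[(2S,3R)-2-[4-(benzyloxy)-3-methoxyphenyl]-3-(hydroxymethyl)-7-methoxy-2,3-dihydro-1-benzofuran-5-yl]methyl}-4-[(4-{[(1R,2S)-1-[4-(benzyloxy)-3-methoxyphenyl]-1,3-dihydroxypropan-2-yl]oxy}-3-methoxyphenyl)methyl]oxolan-2-one
Product: 41 (3R,4R)-3-{[(2S,3R)-2-(4-hydroxy-3-methoxyphenyl)-3-(hydroxymethyl)-7-methoxy-2,3-dihydro-1-benzofuran-5-yl]methyl}-4-[(4-{[(1R,2S)-1,3-dihydroxy-1-(4-hydroxy-3-methoxyphenyl)propan-2-yl]oxy}-3-methoxyphenyl)methyl]oxolan-2-one (CNP0265599.1)
Conditions: H2 (1 atm), Pd/C, EtOAc/MeOH, rt; stopped after uptake of 3 equiv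
Reagents that add atoms: none
Why: Hydrogenolysis of the three aryl benzyl ethers under neutral conditions; O-benzyl cleavage is expected to be faster than cleavage of the benzylic C7–OH and coumaran C2–O bonds, so the reaction is stopped at the calculated uptake.

## Compound list

1 | furfural (furan-2-carbaldehyde) | O=Cc1ccco1 | starting material
2 | furfural 2,5-endoperoxide (2,3,7-trioxabicyclo[2.2.1]hept-5-ene-1-carbaldehyde) | O=CC12C=CC(OO1)O2 | intermediate
3 | 5-hydroxyfuran-2(5H)-one (racemic hemiacetal) | O=C1C=CC(O)O1 | intermediate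
4 | (−)-menthol, (1R,2S,5R)-5-methyl-2-(propan-2-yl)cyclohexan-1-ol | CC(C)[C@@H]1CC[C@@H](C)C[C@H]1O | starting material
5 | (5R)-5-{[(1R,2S,5R)-5-methyl-2-(propan-2-yl)cyclohexyl]oxy}furan-2(5H)-one | O=C1C=C[C@H](O[C@@H]2C[C@H](C)CC[C@H]2C(C)C)O1 | intermediate
6 | vanillin (4-hydroxy-3-methoxybenzaldehyde) | COc1cc(C=O)ccc1O | starting material
7 | 4-(1,3-dithian-2-yl)-2-methoxyphenol | COc1cc(C2SCCCS2)ccc1O | intermediate
8 | methyl (2R)-2,3-dihydroxypropanoate | COC(=O)[C@H](O)CO | starting material
9 | methyl (2R)-3-[(tert-butyldiphenylsilyl)oxy]-2-hydroxypropanoate | COC(=O)[C@H](O)CO[Si](c1ccccc1)(c1ccccc1)C(C)(C)C | intermediate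
10 | methyl (2S)-3-[(tert-butyldiphenylsilyl)oxy]-2-[4-(1,3-dithian-2-yl)-2-methoxyphenoxy]propanoate | COC(=O)[C@@H](Oc1ccc(C2SCCCS2)cc1OC)CO[Si](c1ccccc1)(c1ccccc1)C(C)(C)C | intermediate
11 | (2S)-3-[(tert-butyldiphenylsilyl)oxy]-2-[4-(1,3-dithian-2-yl)-2-methoxyphenoxy]-N-methoxy-N-methylpropanamide | CON(C)C(=O)[C@@H](Oc1ccc(C2SCCCS2)cc1OC)CO[Si](c1ccccc1)(c1ccccc1)C(C)(C)C | intermediate
12 | 1-(benzyloxy)-4-bromo-2-methoxybenzene | COc1cc(Br)ccc1OCc1ccccc1 | starting material
13 | [4-(benzyloxy)-3-methoxyphenyl]magnesium bromide | COc1cc([Mg]Br)ccc1OCc1ccccc1 | intermediate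
14 | (2S)-1-[4-(benzyloxy)-3-methoxyphenyl]-3-[(tert-butyldiphenylsilyl)oxy]-2-[4-(1,3-dithian-2-yl)-2-methoxyphenoxy]propan-1-one | COc1cc(C(=O)[C@@H](Oc2ccc(C3SCCCS3)cc2OC)CO[Si](c2ccccc2)(c2ccccc2)C(C)(C)C)ccc1OCc1ccccc1 | intermediate
15 | (1R,2S)-1-[4-(benzyloxy)-3-methoxyphenyl]-3-[(tert-butyldiphenylsilyl)oxy]-2-[4-(1,3-dithian-2-yl)-2-methoxyphenoxy]propan-1-ol (erythro) | COc1cc([C@@H](O)[C@H](CO[Si](c2ccccc2)(c2ccccc2)C(C)(C)C)Oc2ccc(C3SCCCS3)cc2OC)ccc1OCc1ccccc1 | intermediate
16 | 2-(4-{[(1R,2S)-1-[4-(benzyloxy)-3-methoxyphenyl]-1-[(tert-butyldimethylsilyl)oxy]-3-[(tert-butyldiphenylsilyl)oxy]propan-2-yl]oxy}-3-methoxyphenyl)-1,3-dithiane | COc1cc([C@@H](O[Si](C)(C)C(C)(C)C)[C@H](CO[Si](c2ccccc2)(c2ccccc2)C(C)(C)C)Oc2ccc(C3SCCCS3)cc2OC)ccc1OCc1ccccc1 | intermediate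
17 | methyl 3-bromo-4-hydroxy-5-methoxybenzoate | COC(=O)c1cc(Br)c(O)c(OC)c1 | starting material
18 | methyl 3-bromo-5-methoxy-4-(methoxymethoxy)benzoate | COCOc1c(Br)cc(C(=O)OC)cc1OC | intermediate
19 | methyl 3-[2-(benzyloxy)-2-oxoethyl]-5-methoxy-4-(methoxymethoxy)benzoate | COCOc1c(CC(=O)OCc2ccccc2)cc(C(=O)OC)cc1OC | intermediate
20 | [3-methoxy-5-(methoxycarbonyl)-2-(methoxymethoxy)phenyl]acetic acid | COCOc1c(CC(=O)O)cc(C(=O)OC)cc1OC | intermediate
21 | (4S)-4-benzyl-1,3-oxazolidin-2-one | O=C1N[C@@H](Cc2ccccc2)CO1 | starting material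
22 | mixed anhydride of acid 20 with 2,2-dimethylpropanoic acid | COCOc1c(CC(=O)OC(=O)C(C)(C)C)cc(C(=O)OC)cc1OC | intermediate
23 | methyl 3-{2-[(4S)-4-benzyl-2-oxo-1,3-oxazolidin-3-yl]-2-oxoethyl}-5-methoxy-4-(methoxymethoxy)benzoate | COCOc1c(CC(=O)N2[C@@H](Cc3ccccc3)COC2=O)cc(C(=O)OC)cc1OC | intermediate
24 | 4-(benzyloxy)-3-methoxybenzaldehyde | COc1cc(C=O)ccc1OCc1ccccc1 | starting material
25 | dibutylboron (Z)-enolate of imide 23 | CCCCB(CCCC)O/C(=C\c1cc(C(=O)OC)cc(OC)c1OCOC)N1[C@@H](Cc2ccccc2)COC1=O | intermediate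
26 | (4S)-4-benzyl-3-[(2S,3S)-3-[4-(benzyloxy)-3-methoxyphenyl]-3-hydroxy-2-[3-methoxy-5-(methoxycarbonyl)-2-(methoxymethoxy)phenyl]propanoyl]-1,3-oxazolidin-2-one | COCOc1c([C@H](C(=O)N2[C@@H](Cc3ccccc3)COC2=O)[C@H](O)c2ccc(OCc3ccccc3)c(OC)c2)cc(C(=O)OC)cc1OC | intermediate
27 | methyl 3-[(1S,2R)-1-[4-(benzyloxy)-3-methoxyphenyl]-1,3-dihydroxypropan-2-yl]-5-methoxy-4-(methoxymethoxy)benzoate | COCOc1c([C@H](CO)[C@H](O)c2ccc(OCc3ccccc3)c(OC)c2)cc(C(=O)OC)cc1OC | intermediate
28 | methyl 3-[(1S,2R)-1-[4-(benzyloxy)-3-methoxyphenyl]-1,3-dihydroxypropan-2-yl]-4-hydroxy-5-methoxybenzoate | Oc1c([C@H](CO)[C@H](O)c2ccc(OCc3ccccc3)c(OC)c2)cc(C(=O)OC)cc1OC | intermediate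
29 | methyl (2S,3R)-2-[4-(benzyloxy)-3-methoxyphenyl]-3-(hydroxymethyl)-7-methoxy-2,3-dihydro-1-benzofuran-5-carboxylate | COC(=O)c1cc(OC)c2c(c1)[C@H](CO)[C@@H](c1ccc(OCc3ccccc3)c(OC)c1)O2 | intermediate
30 | methyl (2S,3R)-2-[4-(benzyloxy)-3-methoxyphenyl]-3-{[(tert-butyldimethylsilyl)oxy]methyl}-7-methoxy-2,3-dihydro-1-benzofuran-5-carboxylate | COC(=O)c1cc(OC)c2c(c1)[C@H](CO[Si](C)(C)C(C)(C)C)[C@@H](c1ccc(OCc3ccccc3)c(OC)c1)O2 | intermediate
31 | [(2S,3R)-2-[4-(benzyloxy)-3-methoxyphenyl]-3-{[(tert-butyldimethylsilyl)oxy]methyl}-7-methoxy-2,3-dihydro-1-benzofuran-5-yl]methanol | OCc1cc(OC)c2c(c1)[C@H](CO[Si](C)(C)C(C)(C)C)[C@@H](c1ccc(OCc3ccccc3)c(OC)c1)O2 | intermediate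
32 | (2S,3R)-2-[4-(benzyloxy)-3-methoxyphenyl]-5-(bromomethyl)-3-{[(tert-butyldimethylsilyl)oxy]methyl}-7-methoxy-2,3-dihydro-1-benzofuran | BrCc1cc(OC)c2c(c1)[C@H](CO[Si](C)(C)C(C)(C)C)[C@@H](c1ccc(OCc3ccccc3)c(OC)c1)O2 | intermediate
33 | 2-lithio derivative of dithiane 16 (lithium on the dithiane C2) | COc1cc([C@@H](O[Si](C)(C)C(C)(C)C)[C@H](CO[Si](c2ccccc2)(c2ccccc2)C(C)(C)C)Oc2ccc(C3([Li])SCCCS3)cc2OC)ccc1OCc1ccccc1 | intermediate
34 | lithium (4R,5R)-4-(2-ArAB-1,3-dithian-2-yl)-5-(Men-oxy)-4,5-dihydrofuran-2-olate | COc1cc([C@@H](O[Si](C)(C)C(C)(C)C)[C@H](CO[Si](c2ccccc2)(c2ccccc2)C(C)(C)C)Oc2ccc(C3(SCCCS3)[C@H]4[C@H](O[C@@H]5C[C@H](C)CC[C@H]5C(C)C)OC(O[Li])=C4)cc2OC)ccc1OCc1ccccc1 | intermediate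
35 | (3R,4R,5R)-3-(ArCD-methyl)-4-(2-ArAB-1,3-dithian-2-yl)-5-(Men-oxy)oxolan-2-one | COc1cc([C@@H](O[Si](C)(C)C(C)(C)C)[C@H](CO[Si](c2ccccc2)(c2ccccc2)C(C)(C)C)Oc2ccc(C3(SCCCS3)[C@H]4[C@H](O[C@@H]5C[C@H](C)CC[C@H]5C(C)C)OC(=O)[C@@H]4Cc4cc(OC)c5c(c4)[C@H](CO[Si](C)(C)C(C)(C)C)[C@@H](c4ccc(OCc6ccccc6)c(OC)c4)O5)cc2OC)ccc1OCc1ccccc1 | intermediate
36 | (3R,4R,5R)-3-(ArCD-methyl)-4-(ArAB-methyl)-5-(Men-oxy)oxolan-2-one | COc1cc([C@@H](O[Si](C)(C)C(C)(C)C)[C@H](CO[Si](c2ccccc2)(c2ccccc2)C(C)(C)C)Oc2ccc(C[C@H]4[C@H](O[C@@H]5C[C@H](C)CC[C@H]5C(C)C)OC(=O)[C@@H]4Cc4cc(OC)c5c(c4)[C@H](CO[Si](C)(C)C(C)(C)C)[C@@H](c4ccc(OCc6ccccc6)c(OC)c4)O5)cc2OC)ccc1OCc1ccccc1 | intermediate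
37 | potassium (2R,3R)-2-(ArCD-methyl)-3-(ArAB-methyl)-4-oxobutanoate | COc1cc([C@@H](O[Si](C)(C)C(C)(C)C)[C@H](CO[Si](c2ccccc2)(c2ccccc2)C(C)(C)C)Oc2ccc(C[C@@H](C=O)[C@@H](Cc4cc(OC)c5c(c4)[C@H](CO[Si](C)(C)C(C)(C)C)[C@@H](c4ccc(OCc6ccccc6)c(OC)c4)O5)C(=O)[O-])cc2OC)ccc1OCc1ccccc1.[K+] | intermediate
38 | potassium (2R,3R)-2-(ArCD-methyl)-4-hydroxy-3-(ArAB-methyl)butanoate | COc1cc([C@@H](O[Si](C)(C)C(C)(C)C)[C@H](CO[Si](c2ccccc2)(c2ccccc2)C(C)(C)C)Oc2ccc(C[C@@H](CO)[C@@H](Cc4cc(OC)c5c(c4)[C@H](CO[Si](C)(C)C(C)(C)C)[C@@H](c4ccc(OCc6ccccc6)c(OC)c4)O5)C(=O)[O-])cc2OC)ccc1OCc1ccccc1.[K+] | intermediate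
39 | (3R,4R)-3-(ArCD-methyl)-4-(ArAB-methyl)oxolan-2-one | COc1cc([C@@H](O[Si](C)(C)C(C)(C)C)[C@H](CO[Si](c2ccccc2)(c2ccccc2)C(C)(C)C)Oc2ccc(C[C@H]4COC(=O)[C@@H]4Cc4cc(OC)c5c(c4)[C@H](CO[Si](C)(C)C(C)(C)C)[C@@H](c4ccc(OCc6ccccc6)c(OC)c4)O5)cc2OC)ccc1OCc1ccccc1 | intermediate
40 | (3R,4R)-3-{[(2S,3R)-2-[4-(benzyloxy)-3-methoxyphenyl]-3-(hydroxymethyl)-7-methoxy-2,3-dihydro-1-benzofuran-5-yl]methyl}-4-[(4-{[(1R,2S)-1-[4-(benzyloxy)-3-methoxyphenyl]-1,3-dihydroxypropan-2-yl]oxy}-3-methoxyphenyl)methyl]oxolan-2-one | COc1cc([C@@H](O)[C@H](CO)Oc2ccc(C[C@H]4COC(=O)[C@@H]4Cc4cc(OC)c5c(c4)[C@H](CO)[C@@H](c4ccc(OCc6ccccc6)c(OC)c4)O5)cc2OC)ccc1OCc1ccccc1 | intermediate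
41 | (3R,4R)-3-{[(2S,3R)-2-(4-hydroxy-3-methoxyphenyl)-3-(hydroxymethyl)-7-methoxy-2,3-dihydro-1-benzofuran-5-yl]methyl}-4-[(4-{[(1R,2S)-1,3-dihydroxy-1-(4-hydroxy-3-methoxyphenyl)propan-2-yl]oxy}-3-methoxyphenyl)methyl]oxolan-2-one (CNP0265599.1) | COc1cc([C@@H](O)[C@H](CO)Oc2ccc(C[C@H]3COC(=O)[C@@H]3Cc3cc(OC)c4c(c3)[C@H](CO)[C@@H](c3ccc(O)c(OC)c3)O4)cc2OC)ccc1O | target

## Step count and least certain steps

Total step count: 24 (steps 1–2 butenolide 5, steps 3–9 dithiane 16, steps 10–19 bromide 32, step 20 union, steps 21–24 endgame). Longest linear sequence: 15 steps (17 → 41, steps 10–24).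

Step 20 (key step). The most likely failure is incomplete C-alkylation of enolate 34: the hindered enolate may be protonated, or may react too slowly with the solvolysis-prone bromide 32, so that the simple Michael adduct is obtained. A second risk is consumption of 32 by unreacted anion 33 if the conjugate addition has not finished when the bromide is added. The fallback separates the two bond formations. Anion 33 (from 16) is added to 5 at −78 °C and the enolate is quenched with NH4Cl to give the isolated Michael adduct (4R,5R)-4-(2-ArAB-1,3-dithian-2-yl)-5-(Men-oxy)oxolan-2-one F1. F1 is then deprotonated with LiN(SiMe3)2 in THF/DMPU at −78 °C and alkylated with 32, which can now be used in excess, again trans to the C4 substituent; this returns to the route at 35.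

Step 8. The risk is poor facial selectivity if zinc does not hold the ketone and the weakly basic aryloxy oxygen in one chelate; a competing non-chelated (Felkin–Anh) pathway would give the threo alcohol. The fallback sets C7 in a C–C bond formation instead of a reduction. Ester 10 is reduced with iBu2AlH (CH2Cl2, −78 °C) to (2S)-3-[(tert-butyldiphenylsilyl)oxy]-2-[4-(1,3-dithian-2-yl)-2-methoxyphenoxy]propanal F2. Grignard reagent 13 (from 12) is added in THF at −78 °C; under Felkin–Anh control, with the polar aryloxy group anti to the incoming aryl, the anti alcohol 15 is expected, where the route is rejoined.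

Step 11. The risk is slow oxidative addition or transmetalation at the bromide flanked by the MOM ether, with protodezincation of the Reformatsky reagent taking over. The fallback builds the acetic acid side chain from an allyl group. Bromide 18 undergoes Stille coupling with allyltributylstannane (Pd(PPh3)4, toluene, 100 °C) to methyl 5-methoxy-4-(methoxymethoxy)-3-(prop-2-en-1-yl)benzoate F3. Lemieux–Johnson cleavage (OsO4 cat., NaIO4, THF/H2O) gives methyl 5-methoxy-4-(methoxymethoxy)-3-(2-oxoethyl)benzoate F4, and Pinnick oxidation (NaClO2, NaH2PO4, 2-methylbut-2-ene) gives acid 20.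

Step 15. The risks are competing reduction of the methyl benzoate and retro-aldol cleavage of the α-aryl β-hydroxy imide under the basic borohydride conditions. The fallback removes the auxiliary hydrolytically and reduces at the acid stage. Aldol 26 is cleaved with LiOH/H2O2 (THF/H2O, 0 °C) to (2S,3S)-3-[4-(benzyloxy)-3-methoxyphenyl]-3-hydroxy-2-[3-methoxy-5-(methoxycarbonyl)-2-(methoxymethoxy)phenyl]propanoic acid F5. BH3·SMe2 (THF, 0 °C) then reduces the carboxylic acid in preference to the methyl ester and gives diol 27.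

Step 24. The risk is over-reduction: once ring A is a free p-hydroxyphenyl group the C7–OH bond is doubly activated towards hydrogenolysis, and the coumaran C2–O bond may also be cleaved on long exposure. The fallback changes the order of deprotection. Lactone 39 is hydrogenolysed first (H2, Pd/C, EtOAc) while the C7 oxygen is still silylated, giving the tris-phenol (3R,4R)-3-{[(2S,3R)-3-{[(tert-butyldimethylsilyl)oxy]methyl}-2-(4-hydroxy-3-methoxyphenyl)-7-methoxy-2,3-dihydro-1-benzofuran-5-yl]methyl}-4-[(4-{[(1R,2S)-1-[(tert-butyldimethylsilyl)oxy]-3-[(tert-butyldiphenylsilyl)oxy]-1-(4-hydroxy-3-methoxyphenyl)propan-2-yl]oxy}-3-methoxyphenyl)methyl]oxolan-2-one F6. F6 is then desilylated with HF·pyridine (THF/pyridine, 0 °C) to give 41.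

## Further compounds

F1 | step 20 | (4R,5R)-4-(2-ArAB-1,3-dithian-2-yl)-5-(Men-oxy)oxolan-2-one | COc1cc([C@@H](O[Si](C)(C)C(C)(C)C)[C@H](CO[Si](c2ccccc2)(c2ccccc2)C(C)(C)C)Oc2ccc(C3(SCCCS3)[C@H]4[C@H](O[C@@H]5C[C@H](C)CC[C@H]5C(C)C)OC(=O)C4)cc2OC)ccc1OCc1ccccc1
F2 | step 8 | (2S)-3-[(tert-butyldiphenylsilyl)oxy]-2-[4-(1,3-dithian-2-yl)-2-methoxyphenoxy]propanal | O=C[C@@H](Oc1ccc(C2SCCCS2)cc1OC)CO[Si](c1ccccc1)(c1ccccc1)C(C)(C)C
F3 | step 11 | methyl 5-methoxy-4-(methoxymethoxy)-3-(prop-2-en-1-yl)benzoate | COCOc1c(CC=C)cc(C(=O)OC)cc1OC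
F4 | step 11 | methyl 5-methoxy-4-(methoxymethoxy)-3-(2-oxoethyl)benzoate | COCOc1c(CC=O)cc(C(=O)OC)cc1OC
F5 | step 15 | (2S,3S)-3-[4-(benzyloxy)-3-methoxyphenyl]-3-hydroxy-2-[3-methoxy-5-(methoxycarbonyl)-2-(methoxymethoxy)phenyl]propanoic acid | COCOc1c([C@H](C(=O)O)[C@H](O)c2ccc(OCc3ccccc3)c(OC)c2)cc(C(=O)OC)cc1OC
F6 | step 24 | (3R,4R)-3-{[(2S,3R)-3-{[(tert-butyldimethylsilyl)oxy]methyl}-2-(4-hydroxy-3-methoxyphenyl)-7-methoxy-2,3-dihydro-1-benzofuran-5-yl]methyl}-4-[(4-{[(1R,2S)-1-[(tert-butyldimethylsilyl)oxy]-3-[(tert-butyldiphenylsilyl)oxy]-1-(4-hydroxy-3-methoxyphenyl)propan-2-yl]oxy}-3-methoxyphenyl)methyl]oxolan-2-one | COc1cc([C@@H](O[Si](C)(C)C(C)(C)C)[C@H](CO[Si](c2ccccc2)(c2ccccc2)C(C)(C)C)Oc2ccc(C[C@H]4COC(=O)[C@@H]4Cc4cc(OC)c5c(c4)[C@H](CO[Si](C)(C)C(C)(C)C)[C@@H](c4ccc(O)c(OC)c4)O5)cc2OC)ccc1O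
A1 | alternative 1 | (2S)-6-bromo-8-methoxy-2-{3-methoxy-4-[(4-methylbenzenesulfonyl)oxy]phenyl}-2,3-dihydro-4H-chromen-4-one | O=C1C[C@@H](c2ccc(OS(=O)(=O)c3ccc(C)cc3)c(OC)c2)Oc2c(OC)cc(Br)cc21
A2 | alternative 1 | methyl (2S,3S)-5-bromo-7-methoxy-2-{3-methoxy-4-[(4-methylbenzenesulfonyl)oxy]phenyl}-2,3-dihydro-1-benzofuran-3-carboxylate (trans) | Brc3cc(OC)c4c(c3)[C@H](C(=O)OC)[C@@H](c3ccc(OS(=O)(=O)c5ccc(C)cc5)c(OC)c3)O4
A3 | alternative 2 | methyl 2-diazo-2-[2-{[4-(benzyloxy)-3-methoxyphenyl]methoxy}-3-methoxy-5-({[tri(propan-2-yl)silyl]oxy}methyl)phenyl]acetate | COC(=O)C(=[N+]=[N-])c1cc(CO[Si](C(C)C)(C(C)C)C(C)C)cc(OC)c1OCc1ccc(OCc2ccccc2)c(OC)c1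
A4 | alternative 2 | methyl (2S,3R)-2-[4-(benzyloxy)-3-methoxyphenyl]-7-methoxy-5-({[tri(propan-2-yl)silyl]oxy}methyl)-2,3-dihydro-1-benzofuran-3-carboxylate (cis) | CC(C)[Si](OCc3cc(OC)c4c(c3)[C@@H](C(=O)OC)[C@@H](c3ccc(OCc5ccccc5)c(OC)c3)O4)(C(C)C)C(C)C
A5 | alternative 3 | 2-[(2R)-1-[4-(benzyloxy)-3-methoxyphenyl]-1,3-dihydroxypropan-2-yl]-4-bromo-6-methoxyphenol (either configuration at C1 of the chain) | COc1cc(Br)cc([C@H](CO)C(O)c2ccc(OCc3ccccc3)c(OC)c2)c1O
A6 | alternative 3 | [(2S,3R)-2-[4-(benzyloxy)-3-methoxyphenyl]-5-bromo-7-methoxy-2,3-dihydro-1-benzofuran-3-yl]methanol | Brc3cc(OC)c4c(c3)[C@H](CO)[C@@H](c3ccc(OCc5ccccc5)c(OC)c3)O4
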